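The target is cut at the bond between the bridging CH2 and C4 of ring B (the enolised acyl-trione). Knoevenagel condensation with in-situ hydride transfer re-forms this bond from a ring A aldehyde and an enantiopure ring B core. In ring A (the cyclopentane) three contiguous carbons guide the plan. C2' (tertiary carbinol) is read as a ketone carbonyl, C1' (bridge CH2) as its enolate carbon, and C5' (isopropenyl) as the β-carbon of an enone. One copper-catalysed operation thus unites cyclopentenone, isopropenylmagnesium bromide and formaldehyde. It forges the C5'–isopropenyl and C1'–CH2 bonds and both stereocentres, trans, without ring closure. Its precursors are three achiral commercial compounds.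

Key step: step 1

Assumption: the target and the ring B core are treated as the single enol tautomers drawn (the C6 descriptor refers to them), and the ligand antipode that gives the 3R adduct is settled in a trial run, both antipodes being commercial.

**Fragment 1 (ring A)**

Step 1
Reactants: 1 cyclopent-2-en-1-one; 2 isopropenylmagnesium bromide; 3 formaldehyde (monomeric gas, from thermally cracked paraformaldehyde)
Product: 5 (2R,3R)-2-(hydroxymethyl)-3-(prop-1-en-2-yl)cyclopentan-1-one, via bromomagnesium enolate 4 (not isolated)
Conditions: CuBr·SMe2 (5 mol %), (R)-1-[(Sp)-2-(diphenylphosphino)ferrocenyl]ethyldicyclohexylphosphine (6 mol %), tBuOMe, −75 °C, slow parallel addition of 1 and 2 (1.2 equiv); then gaseous 3 in a N2 stream, −75 → −40 °C; sat. aq. NH4Cl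
Reagents that add atoms: none
Why: Transmetallation of 2 onto the diphosphine-bound monovalent copper gives an alkenylcuprate that binds the C2=C3 bond of 1, adds oxidatively at C3 to a trivalent copper intermediate and releases the C3–isopropenyl bond by reductive elimination, leaving the regiodefined C1–C2 magnesium enolate 4. The closest known reaction type is the copper/ferrocenyl-diphosphine-catalysed asymmetric conjugate addition of Grignard reagents to cyclic enones, joined to the classical capture of the resulting enolate by monomeric formaldehyde in three-component cyclopentanone syntheses. No ring is closed, so no mode of closure has to be judged, and the two new C–C bonds are made on the intact five-membered ring. C3 (later C5') is set by the chiral pocket of the ligand, which leaves one face of the bound enone open, and C2 (later C1') by approach of formaldehyde to the enolate face opposite the new isopropenyl group, a trans outcome that is also the thermodynamic one because C2 stays epimerisable. The step needs 1,4- over 1,2-addition and capture at C2 only: slow parallel addition keeps free Grignard reagent and free enone scarce, so that the copper cycle outruns direct carbonyl attack and enolate-to-enone Michael addition, and 4, born regiospecifically, meets the very electrophilic gas before it can equilibrate. The mild NH4Cl quench keeps the β-hydroxy ketone from dehydrating.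

Step 2
Reactants: 5 (2R,3R)-2-(hydroxymethyl)-3-(prop-1-en-2-yl)cyclopentan-1-one
Product: 6 (2R,3R)-2-{[(tert-butyldimethylsilyl)oxy]methyl}-3-(prop-1-en-2-yl)cyclopentan-1-one
Conditions: TBSCl, imidazole, CH2Cl2, 0 °C → rt
Reagents that add atoms: tert-butyldimethylsilyl chloride, CC(C)(C)[Si](C)(C)Cl
Why: Imidazole-promoted silylation of the primary alcohol is mild enough not to trigger β-elimination, blocks retro-aldol loss of formaldehyde in the next step and enlarges the arm for facial control.

Step 3
Reactants: 6 (2R,3R)-2-{[(tert-butyldimethylsilyl)oxy]methyl}-3-(prop-1-en-2-yl)cyclopentan-1-one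
Product: 7 (1R,2R,3R)-2-{[(tert-butyldimethylsilyl)oxy]methyl}-1-methyl-3-(prop-1-en-2-yl)cyclopentan-1-ol
Conditions: anhydrous CeCl3, MeMgBr, THF, −78 °C, then 6, −78 °C; sat. aq. NH4Cl
Reagents that add atoms: methylmagnesium bromide, C[Mg]Br
Why: In this organocerium 1,2-addition the weakly basic methylcerium reagent attacks the ketone without enolisation or β-elimination of the silyloxy group and comes in from the face opposite the neighbouring CH2OTBS arm, so the new hydroxyl ends cis to the arm and trans to isopropenyl (1R), any minor epimer being removable by chromatography.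

Step 4
Reactants: 7 (1R,2R,3R)-2-{[(tert-butyldimethylsilyl)oxy]methyl}-1-methyl-3-(prop-1-en-2-yl)cyclopentan-1-ol
Product: 8 (1R,2R,3R)-2-(hydroxymethyl)-1-methyl-3-(prop-1-en-2-yl)cyclopentan-1-ol
Conditions: Bu4NF, THF, 0 °C → rt
Reagents that add atoms: none
Why: Fluoride-driven desilylation, powered by the strong Si–F bond, frees the primary alcohol under non-acidic conditions that spare the tertiary alcohol and the isopropenyl group.

Step 5
Reactants: 8 (1R,2R,3R)-2-(hydroxymethyl)-1-methyl-3-(prop-1-en-2-yl)cyclopentan-1-ol
Product: 9 (1S,2R,5R)-2-hydroxy-2-methyl-5-(prop-1-en-2-yl)cyclopentane-1-carbaldehyde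
Conditions: (2,2,6,6-tetramethylpiperidin-1-yl)oxyl (TEMPO, 10 mol %), PhI(OAc)2, CH2Cl2, rt; used promptly
Reagents that add atoms: none
Why: The oxoammonium (TEMPO/PhI(OAc)2) oxidation acts only on the primary alcohol because the tertiary one has no carbinol hydrogen, stops at the aldehyde in dry CH2Cl2, leaves the alkene alone, and does not endanger C1' since the aldehyde trans to isopropenyl is the more stable epimer.

**Fragment 2 (ring B core)**

Step 6
Reactants: 10 ethyl (R)-3-hydroxybutanoate
Product: 12 ethyl (2R)-2-[(1R)-1-hydroxyethyl]-5-methylhex-4-enoate, via dilithio alkoxide enolate 11 (not isolated)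
Conditions: LiN(iPr)2 (2.2 equiv), THF, −78 → −20 °C; prenyl bromide, DMPU, −78 → 0 °C; sat. aq. NH4Cl
Reagents that add atoms: prenyl bromide (1-bromo-3-methylbut-2-ene), CC(C)=CCBr
Why: In this Fráter–Seebach alkylation the lithium-chelated alkoxide enolate 11 is attacked by the allylic bromide on the face anti to the methyl group on the carbinol carbon, which gives the 2,3-anti (2R) product.

Step 7
Reactants: 12 ethyl (2R)-2-[(1R)-1-hydroxyethyl]-5-methylhex-4-enoate
Product: 14 ethyl (2S)-2-[(1R)-1-hydroxyethyl]-2,5-dimethylhex-4-enoate, via dilithio alkoxide enolate 13 (not isolated)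
Conditions: LiN(iPr)2 (2.5 equiv), THF, −78 → −10 °C; MeI, DMPU, −78 → 0 °C; sat. aq. NH4Cl
Reagents that add atoms: iodomethane, CI
Why: In this second Fráter–Seebach alkylation re-enolisation flattens C2 and MeI again enters the chelated enolate 13 anti to the carbinol methyl group, so the order prenyl-then-methyl fixes the quaternary centre as 2S, the sense needed for C6 of ring B, and removal of the minor diastereomer at this stage secures the enantiopurity of all later core compounds.

Step 8
Reactants: 14 ethyl (2S)-2-[(1R)-1-hydroxyethyl]-2,5-dimethylhex-4-enoate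
Product: 15 ethyl (2S)-2-acetyl-2,5-dimethylhex-4-enoate
Conditions: Dess–Martin periodinane, CH2Cl2, 0 °C → rt
Reagents that add atoms: none
Why: Dess–Martin oxidation turns the hindered secondary alcohol, whose stereochemical duty is done, into the methyl ketone under non-nucleophilic conditions that avoid retro-Claisen cleavage and cannot touch the non-enolisable quaternary centre.

Step 9
Reactants: 15 ethyl (2S)-2-acetyl-2,5-dimethylhex-4-enoate
Product: 16 ethyl (2S)-2-methyl-2-(3-methylbut-2-en-1-yl)-3,5-dioxohexanoate
Conditions: MgBr2·OEt2 (2.5 equiv), iPr2NEt (3 equiv), 1-acetylbenzotriazole (1.2 equiv), CH2Cl2, rt; 1 M HCl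
Reagents that add atoms: 1-acetylbenzotriazole, CC(=O)n1nnc2ccccc12
Why: In this crossed Claisen C-acylation by soft enolisation, MgBr2 coordination lets the amine enolise the only enolisable position (the CH3 group), the acylbenzotriazole acylates at carbon, and the absence of strong base or alkoxide prevents both retro-Claisen cleavage and premature ring closure to the achiral, acyl-free trione.

Step 10
Reactants: 17 (S)-2-methylbutanoic acid
Product: 18 (S)-2-methylbutanoyl chloride
Conditions: (COCl)2, N,N-dimethylformamide (cat.), CH2Cl2, 0 °C → rt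
Reagents that add atoms: oxalyl chloride, O=C(Cl)C(=O)Cl
Why: Vilsmeier-type activation with oxalyl chloride gives the acid chloride without any base, so the α-stereocentre is not enolised.

Step 11
Reactants: 16 ethyl (2S)-2-methyl-2-(3-methylbut-2-en-1-yl)-3,5-dioxohexanoate; 18 (S)-2-methylbutanoyl chloride
Product: 19 ethyl (2S,6S)-4-acetyl-2,6-dimethyl-2-(3-methylbut-2-en-1-yl)-3,5-dioxooctanoate (enol mixture, C4 not defined)
Conditions: MgCl2, pyridine, CH2Cl2, 0 °C → rt; 1 M HCl
Reagents that add atoms: none
Why: In this magnesium-mediated C-acylation of a 1,3-diketone the chelate reacts at its central carbon, pyridine is too weak a base to turn 18 into a ketene, and placing the chiral acyl group next to the former ketone carbonyl (future C1) before ring closure keeps the two flanks of the quaternary carbon different.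

Step 12
Reactants: 19 ethyl (2S,6S)-4-acetyl-2,6-dimethyl-2-(3-methylbut-2-en-1-yl)-3,5-dioxooctanoate
Product: 21 (6R)-3,5-dihydroxy-6-methyl-6-(3-methylbut-2-en-1-yl)-2-[(2S)-2-methylbutanoyl]cyclohexa-2,4-dien-1-one, via dilithio dienolate 20 (not isolated)
Conditions: LiN(iPr)2 (3.3 equiv), THF, −78 → 0 °C; 1 M HCl
Reagents that add atoms: none
Why: In this Dieckmann-type intramolecular Claisen condensation the base removes the acidic methine proton and then, kinetically, a proton of the acetyl CH3 rather than the tertiary α-CH of the chiral side chain, the terminal carbanion of 20 closes ring B on the ester carbon (future C5) in a 6-exo-trig mode, and the doubly stabilised enolate of 21 drives the reaction while the quaternary centre stays a spectator.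

**Union of the fragments**

Step 13
Reactants: 21 (6R)-3,5-dihydroxy-6-methyl-6-(3-methylbut-2-en-1-yl)-2-[(2S)-2-methylbutanoyl]cyclohexa-2,4-dien-1-one; 9 (1S,2R,5R)-2-hydroxy-2-methyl-5-(prop-1-en-2-yl)cyclopentane-1-carbaldehyde
Product: 23 (6R)-3,5-dihydroxy-4-{[(1S,2R,5R)-2-hydroxy-2-methyl-5-(prop-1-en-2-yl)cyclopentyl]methyl}-6-methyl-6-(3-methylbut-2-en-1-yl)-2-[(2S)-2-methylbutanoyl]cyclohexa-2,4-dien-1-one, via alkylidene trione 22 (not isolated)
Conditions: L-proline (20 mol %), diethyl 2,6-dimethyl-1,4-dihydropyridine-3,5-dicarboxylate (Hantzsch ester, 1.1 equiv), CH2Cl2, rt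
Reagents that add atoms: none
Why: In this organocatalytic three-component reductive alkylation a proline-promoted Knoevenagel condensation at C4, the only free nucleophilic carbon of ring B, gives 22, which the Hantzsch ester reduces at once by conjugate hydride transfer, so no new stereocentre arises and bis-addition, dehydration or retro-aldol of the β-hydroxy aldehyde get little time.

**Compound list**

1 | cyclopent-2-en-1-one | O=C1C=CCC1 | starting material
2 | isopropenylmagnesium bromide | C=C(C)[Mg]Br | starting material
3 | formaldehyde | C=O | starting material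
4 | bromomagnesium (3R)-3-(prop-1-en-2-yl)cyclopent-1-en-1-olate | C=C(C)[C@@H]1CCC(O[Mg]Br)=C1 | intermediate (not isolated)
5 | (2R,3R)-2-(hydroxymethyl)-3-(prop-1-en-2-yl)cyclopentan-1-one (trans) | C=C(C)[C@@H]1CCC(=O)[C@H]1CO | intermediate
6 | (2R,3R)-2-{[(tert-butyldimethylsilyl)oxy]methyl}-3-(prop-1-en-2-yl)cyclopentan-1-one | C=C(C)[C@@H]1CCC(=O)[C@H]1CO[Si](C)(C)C(C)(C)C | intermediate
7 | (1R,2R,3R)-2-{[(tert-butyldimethylsilyl)oxy]methyl}-1-methyl-3-(prop-1-en-2-yl)cyclopentan-1-ol (OH cis to the arm) | C=C(C)[C@@H]1CC[C@@](C)(O)[C@H]1CO[Si](C)(C)C(C)(C)C | intermediate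
8 | (1R,2R,3R)-2-(hydroxymethyl)-1-methyl-3-(prop-1-en-2-yl)cyclopentan-1-ol | C=C(C)[C@@H]1CC[C@@](C)(O)[C@H]1CO | intermediate
9 | (1S,2R,5R)-2-hydroxy-2-methyl-5-(prop-1-en-2-yl)cyclopentane-1-carbaldehyde | C=C(C)[C@@H]1CC[C@@](C)(O)[C@H]1C=O | intermediate
10 | ethyl (R)-3-hydroxybutanoate | CCOC(=O)C[C@@H](C)O | starting material
11 | dilithio alkoxide enolate of 10, (3R)-1-ethoxy-1,3-bis(lithiooxy)but-1-ene | CCOC(O[Li])=C[C@@H](C)O[Li] | intermediate (not isolated)
12 | ethyl (2R)-2-[(1R)-1-hydroxyethyl]-5-methylhex-4-enoate | CCOC(=O)[C@H](CC=C(C)C)[C@@H](C)O | intermediate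
13 | dilithio alkoxide enolate of 12, 1-ethoxy-1-(lithiooxy)-2-[(1R)-1-(lithiooxy)ethyl]-5-methylhexa-1,4-diene | CCOC(O[Li])=C(CC=C(C)C)[C@@H](C)O[Li] | intermediate (not isolated)
14 | ethyl (2S)-2-[(1R)-1-hydroxyethyl]-2,5-dimethylhex-4-enoate | CCOC(=O)[C@@](C)(CC=C(C)C)[C@@H](C)O | intermediate
15 | ethyl (2S)-2-acetyl-2,5-dimethylhex-4-enoate | CCOC(=O)[C@@](C)(CC=C(C)C)C(C)=O | intermediate
16 | ethyl (2S)-2-methyl-2-(3-methylbut-2-en-1-yl)-3,5-dioxohexanoate | CCOC(=O)[C@@](C)(CC=C(C)C)C(=O)CC(C)=O | intermediate
17 | (S)-2-methylbutanoic acid | CC[C@H](C)C(=O)O | starting material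
18 | (S)-2-methylbutanoyl chloride | CC[C@H](C)C(=O)Cl | intermediate
19 | ethyl (2S,6S)-4-acetyl-2,6-dimethyl-2-(3-methylbut-2-en-1-yl)-3,5-dioxooctanoate | CCOC(=O)[C@@](C)(CC=C(C)C)C(=O)C(C(C)=O)C(=O)[C@@H](C)CC | intermediate
20 | dilithio dienolate of 19 (central enolate plus terminal CH2=C(OLi) enolate of the acetyl group) | CCOC(=O)[C@@](C)(CC=C(C)C)C(=O)C(C(=C)O[Li])=C(O[Li])[C@@H](C)CC | intermediate (not isolated)
21 | (6R)-3,5-dihydroxy-6-methyl-6-(3-methylbut-2-en-1-yl)-2-[(2S)-2-methylbutanoyl]cyclohexa-2,4-dien-1-one (ring B core) | CC[C@H](C)C(=O)C1=C(O)C=C(O)[C@@](C)(CC=C(C)C)C1=O | intermediate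
22 | Knoevenagel adduct of 21 and 9: C4=CH–C1' alkylidene, C3 and C5 as ketones, C1 as enol, ring A as in 9, alkene geometry not fixed | C=C(C)[C@@H]1CC[C@@](C)(O)[C@H]1C=C1C(=O)C(C(=O)[C@@H](C)CC)=C(O)[C@](C)(CC=C(C)C)C1=O | intermediate (not isolated)
23 | (6R)-3,5-dihydroxy-4-{[(1S,2R,5R)-2-hydroxy-2-methyl-5-(prop-1-en-2-yl)cyclopentyl]methyl}-6-methyl-6-(3-methylbut-2-en-1-yl)-2-[(2S)-2-methylbutanoyl]cyclohexa-2,4-dien-1-one | C=C(C)[C@@H]1CC[C@@](C)(O)[C@H]1CC1=C(O)[C@@](C)(CC=C(C)C)C(=O)C(C(=O)[C@@H](C)CC)=C1O | target

Total step count: 13. Longest linear sequence: 7 steps (6, 7, 8, 9, 11, 12, 13).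

**Steps most likely to fail**

Step 1. Several processes may go wrong.
- Enantioface discrimination may be weak, since an sp2 Grignard reagent and the small, flat enone are both demanding partners for the chiral copper catalyst, and the coordinating solvent brought in with 2 can loosen it.
- Direct 1,2-addition may compete.
- Enolate 4 may be lost by proton transfer or by Michael addition to 1.
- The formaldehyde gas may polymerise before it reaches 4.

The fallback separates the two bond formations and sets out from 4. Silylation in the flask (Me3SiCl, Et3N, −75 °C → rt) gives the isolable, regiodefined {[(3R)-3-(prop-1-en-2-yl)cyclopent-1-en-1-yl]oxy}trimethylsilane F1. After purification and a check of its enantiopurity, a Mukaiyama aldol reaction with commercial aqueous formaldehyde (Yb(OTf)3 cat., THF/H2O, rt) should place the hydroxymethyl group at C2 anti to isopropenyl. This comes back to the route at 5. A moderate enantiomeric excess is tolerable in either variant, because coupling with enantiopure 21 turns the minor antipode into a diastereomer of 23 that chromatography should remove.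

Step 13. Amine-catalysed dehydration or retro-aldol opening of the β-hydroxy aldehyde may outrun condensation at its hindered, α-branched carbonyl. A second molecule of 21 may also add to 22 before hydride transfer. The fallback avoids the aldehyde and the amine altogether and sets out from 5, with 21 as partner.
- Mesylation (MsCl, Et3N, CH2Cl2, 0 °C) gives [(1R,5R)-2-oxo-5-(prop-1-en-2-yl)cyclopentyl]methyl methanesulfonate F2.
- F2 eliminates with excess Et3N to (3S)-2-methylidene-3-(prop-1-en-2-yl)cyclopentan-1-one F3.
- Michael addition of C4 of 21 to this exocyclic enone (cat. Et3N, CH2Cl2, rt), followed by thermodynamic protonation (arm trans to isopropenyl), gives (6R)-3,5-dihydroxy-6-methyl-6-(3-methylbut-2-en-1-yl)-2-[(2S)-2-methylbutanoyl]-4-{[(1S,5R)-2-oxo-5-(prop-1-en-2-yl)cyclopentyl]methyl}cyclohexa-2,4-dien-1-one F4.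
- Excess MeMgBr/CeCl3 (THF, −78 °C) first turns ring B into an inert dianion and then adds methyl to the cyclopentanone anti to the arm. This comes back to the route at 23.

Step 12. Several processes may go wrong.
- The second deprotonation may not be clean.
- Liberated ethoxide may deacylate the crowded triacylmethane.
- An enolate oxygen may close on the ester to give an enol lactone.
- The side-chain stereocentre may erode.

The fallback exchanges acyclic stereocontrol for dearomatisation and sets out from 18. Friedel–Crafts acylation of commercial 2-methylbenzene-1,3,5-triol (AlCl3, CH2Cl2/PhNO2) gives (2S)-2-methyl-1-(2,4,6-trihydroxy-3-methylphenyl)butan-1-one F5. Dearomative C-prenylation at the methyl-bearing carbon (prenyl bromide, aq. KOH, 0 °C) gives 21 together with its C6 epimer, (6S)-3,5-dihydroxy-6-methyl-6-(3-methylbut-2-en-1-yl)-2-[(2S)-2-methylbutanoyl]cyclohexa-2,4-dien-1-one F6. The two diastereomers are parted by preparative HPLC, and the route is rejoined at 21.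

**Further compounds**

F1 | step 1 | {[(3R)-3-(prop-1-en-2-yl)cyclopent-1-en-1-yl]oxy}trimethylsilane | C=C(C)[C@@H]1CCC(O[Si](C)(C)C)=C1
F2 | step 13 | [(1R,5R)-2-oxo-5-(prop-1-en-2-yl)cyclopentyl]methyl methanesulfonate | C=C(C)[C@@H]1CCC(=O)[C@H]1COS(C)(=O)=O
F3 | step 13 | (3S)-2-methylidene-3-(prop-1-en-2-yl)cyclopentan-1-one | C=C(C)[C@@H]1CCC(=O)C1=C
F4 | step 13 | (6R)-3,5-dihydroxy-6-methyl-6-(3-methylbut-2-en-1-yl)-2-[(2S)-2-methylbutanoyl]-4-{[(1S,5R)-2-oxo-5-(prop-1-en-2-yl)cyclopentyl]methyl}cyclohexa-2,4-dien-1-one | C=C(C)[C@@H]1CCC(=O)[C@H]1CC1=C(O)[C@@](C)(CC=C(C)C)C(=O)C(C(=O)[C@@H](C)CC)=C1O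
F5 | step 12 | (2S)-2-methyl-1-(2,4,6-trihydroxy-3-methylphenyl)butan-1-one | CC[C@H](C)C(=O)c1c(O)cc(O)c(C)c1O
F6 | step 12 | (6S)-3,5-dihydroxy-6-methyl-6-(3-methylbut-2-en-1-yl)-2-[(2S)-2-methylbutanoyl]cyclohexa-2,4-dien-1-one | CC[C@H](C)C(=O)C1=C(O)C=C(O)[C@](C)(CC=C(C)C)C1=O
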